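The α-methylene-γ-butyrolactone ring (O–C12–C11–C7–C6, germacrane numbering) is closed on an open chain by joining C11 to C7, before the ten-membered ring exists. The step exploits the oxygen triad around C7: C6–O inside the lactone and C8–O beside it are the footprint of a C7–C8 epoxide opened with inversion by a carbanion delivered from O6. The precursor is the diethylphosphonoacetate of a Sharpless-derived threo trans-2,3-epoxy alcohol. Base triggers 5-exo opening (lactone ring, C7 configuration, free C8–OH), and formaldehyde then turns the phosphonate into the exocyclic methylene in the same flask. Nozaki–Hiyama–Kishi closure at C3–C4 follows.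

Key step: step 11

Remark: atoms carry germacranolide numbers (C1–C10 ring, C11–C13 lactone and methylene, C14 methyl, C15 hydroxymethyl); the target is taken as the (1R,3S,6S,7R,8R,10S) isomer of the SMILES, in which O3, O6, C11 on C7, O8 and the oxirane oxygen lie on one face of a flat ring projection.
Remark: step 9 is a kinetic resolution, so no more than half of racemic 15 can be carried on; compounds 1, 2, 6, 8 and 17 are taken as commercial.

Step 1
Reactants: 1 3-[(tert-butyldimethylsilyl)oxy]propanal; 2 ethyl 2-[bis(2,2,2-trifluoroethoxy)phosphoryl]propanoate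
Product: 3 ethyl (2Z)-5-[(tert-butyldimethylsilyl)oxy]-2-methylpent-2-enoate
Conditions: KN(SiMe3)2, 18-crown-6, THF, −78 °C
Reagents that add atoms: none
Why: Still–Gennari olefination, in which the bis(trifluoroethyl) phosphonate makes elimination from the first adduct faster than its equilibration, so the kinetic Z-trisubstituted enoate (the future Z C1=C10 unit with C14) should form.

Step 2
Reactants: 3 ethyl (2Z)-5-[(tert-butyldimethylsilyl)oxy]-2-methylpent-2-enoate
Product: 4 (2Z)-5-[(tert-butyldimethylsilyl)oxy]-2-methylpent-2-en-1-ol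
Conditions: iBu2AlH (2.2 equiv), CH2Cl2, −78 °C; aqueous potassium sodium tartrate
Reagents that add atoms: none
Why: Hydride 1,2-reduction of the conjugated ester by iBu2AlH at low temperature is standard and leaves the Z geometry and the silyl ether untouched.

Step 3
Reactants: 4 (2Z)-5-[(tert-butyldimethylsilyl)oxy]-2-methylpent-2-en-1-ol
Product: 5 {[(3Z)-5-bromo-4-methylpent-3-en-1-yl]oxy}(tert-butyl)dimethylsilane
Conditions: CBr4, PPh3, CH2Cl2, 0 °C
Reagents that add atoms: carbon tetrabromide BrC(Br)(Br)Br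
Why: Appel reaction, in which bromide displaces the oxyphosphonium ion of the primary allylic alcohol in an SN2 sense under neutral conditions, which should keep the Z geometry.

Step 4
Reactants: 5 {[(3Z)-5-bromo-4-methylpent-3-en-1-yl]oxy}(tert-butyl)dimethylsilane; 6 ethynylmagnesium bromide (HC≡CMgBr)
Product: 7 tert-butyldimethyl{[(3Z)-4-methylhept-3-en-6-yn-1-yl]oxy}silane
Conditions: CuBr·SMe2 (10 mol%), THF, 0 °C to 40 °C, excess 6
Reagents that add atoms: none
Why: Copper-catalysed SN2 coupling of an alkynyl Grignard reagent with a primary allylic bromide, a standard route to skipped enynes, should join C8 to C9 with retention of the alkene geometry.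

Step 5
Reactants: 8 but-2-yne-1,4-diol
Product: 9 4-[(4-methoxybenzyl)oxy]but-2-yn-1-ol
Conditions: NaH (1 equiv), THF/DMF, 0 °C to rt, diol in threefold excess
Reagents that add atoms: 4-methoxybenzyl chloride COc1ccc(CCl)cc1
Why: Williamson etherification of the mono-alkoxide of a symmetrical diol used in excess should give mainly the mono-PMB ether.

Step 6
Reactants: 9 4-[(4-methoxybenzyl)oxy]but-2-yn-1-ol
Product: 11 (2Z)-3-iodo-4-[(4-methoxybenzyl)oxy]but-2-en-1-ol, via sodium alkenylaluminate 10 (not isolated)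
Conditions: NaAlH2(OCH2CH2OMe)2, THF, 0 °C to rt; then I2, THF, −78 °C
Reagents that add atoms: iodine II
Why: Hydroxyl-directed trans-hydroalumination of the propargylic alcohol places aluminium on the distal alkyne carbon within a five-membered aluminate, and iodinolysis with retention then gives the Z iodoalkene in which iodine (the site of the later C3–C4 bond) is cis to C6.

Step 7
Reactants: 11 (2Z)-3-iodo-4-[(4-methoxybenzyl)oxy]but-2-en-1-ol
Product: 12 (2Z)-3-iodo-4-[(4-methoxybenzyl)oxy]but-2-enal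
Conditions: MnO2, CH2Cl2, rt, dark
Reagents that add atoms: none
Why: MnO2 oxidises the allylic alcohol selectively to the enal under neutral conditions that should not scramble the iodoalkene geometry.

Step 8
Reactants: 7 tert-butyldimethyl{[(3Z)-4-methylhept-3-en-6-yn-1-yl]oxy}silane; 12 (2Z)-3-iodo-4-[(4-methoxybenzyl)oxy]but-2-enal
Product: 15 rac-(2Z,5E,8Z)-11-[(tert-butyldimethylsilyl)oxy]-2-iodo-1-[(4-methoxybenzyl)oxy]-8-methylundeca-2,5,8-trien-4-ol, via alkenylzirconocene chloride 13 (not isolated), via alkenylmethylzinc 14 (not isolated)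
Conditions: Cp2Zr(H)Cl, CH2Cl2, rt; Me2Zn, toluene, −65 °C; then 12, 0 °C
Reagents that add atoms: none
Why: Syn hydrozirconation of the terminal alkyne gives the E-alkenylzirconocene, transmetalation to zinc and 1,2-addition to the enal then form C6–C7 with the E C7=C8 alkene in place, and C6 is made racemic on purpose because the next step resolves it.

Step 9
Reactants: 15 rac-(2Z,5E,8Z)-11-[(tert-butyldimethylsilyl)oxy]-2-iodo-1-[(4-methoxybenzyl)oxy]-8-methylundeca-2,5,8-trien-4-ol
Product: 16 (1R,2Z)-1-[(2R,3R)-3-{(2Z)-5-[(tert-butyldimethylsilyl)oxy]-2-methylpent-2-en-1-yl}oxiran-2-yl]-3-iodo-4-[(4-methoxybenzyl)oxy]but-2-en-1-ol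
Conditions: Ti(OiPr)4 (20 mol%), D-(−)-diisopropyl tartrate (24 mol%), tBuOOH (0.55 equiv), 4 Å sieves, CH2Cl2, −20 °C
Reagents that add atoms: tert-butyl hydroperoxide CC(C)(C)OO
Why: Sharpless asymmetric epoxidation run as a kinetic resolution, in which with D-(−)-tartrate only the (4S) enantiomer of 15 is epoxidised quickly at the E-disubstituted C7=C8 alkene on the tartrate-fixed face to give the erythro epoxy alcohol, so C7 and C8 are set by the reagent and C6 by selection, while the hindered electron-poor iodoalkene and the isolated C1=C10 alkene should not react.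

Step 10
Reactants: 16 (1R,2Z)-1-[(2R,3R)-3-{(2Z)-5-[(tert-butyldimethylsilyl)oxy]-2-methylpent-2-en-1-yl}oxiran-2-yl]-3-iodo-4-[(4-methoxybenzyl)oxy]but-2-en-1-ol; 17 (diethoxyphosphoryl)acetic acid
Product: 18 (1S,2Z)-1-[(2S,3R)-3-{(2Z)-5-[(tert-butyldimethylsilyl)oxy]-2-methylpent-2-en-1-yl}oxiran-2-yl]-3-iodo-4-[(4-methoxybenzyl)oxy]but-2-en-1-yl (diethoxyphosphoryl)acetate
Conditions: PPh3, diisopropyl azodicarboxylate, THF, 0 °C to rt
Reagents that add atoms: none
Why: Mitsunobu esterification, in which the carboxylate displaces the activated C6–O in an SN2 sense, installs the carbanion tether and at once inverts C6 to the threo relationship that the target needs.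

Step 11
Reactants: 18 (1S,2Z)-1-[(2S,3R)-3-{(2Z)-5-[(tert-butyldimethylsilyl)oxy]-2-methylpent-2-en-1-yl}oxiran-2-yl]-3-iodo-4-[(4-methoxybenzyl)oxy]but-2-en-1-yl (diethoxyphosphoryl)acetate
Product: 20 (4R,5R)-4-{(1R,3Z)-6-[(tert-butyldimethylsilyl)oxy]-1-hydroxy-3-methylhex-3-en-1-yl}-5-{(1Z)-2-iodo-3-[(4-methoxybenzyl)oxy]prop-1-en-1-yl}-3-methylideneoxolan-2-one, via sodium phosphonolactone carbanion 19 (not isolated)
Conditions: NaH (1.05 equiv), THF, 0 °C to 45 °C; then paraformaldehyde, 0 °C to rt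
Reagents that add atoms: paraformaldehyde (as formaldehyde) C=O
Why: Deprotonation gives the phosphonate- and ester-stabilised carbanion at C11, which attacks C7 from the rear of the C7–O oxirane bond (SN2 epoxide alkylation); the alkoxide set free at C8 is quenched by the acidic C11–H, so the resting species is carbanion 19, which then undergoes Horner–Wadsworth–Emmons olefination with formaldehyde to install C13. The closest known reactions are the base-induced cyclisation of 2,3-epoxy alcohol esters of bis-activated acetic acids to γ-lactones, the epoxide-opening first stage of Wadsworth–Emmons cyclopropanation, and the standard methylenation of α-phosphono lactones. The five-membered lactone closes in the 5-exo-tet mode, the three-atom O6–C12 tether holding C11 over C7, whereas attack at C8 would need a 6-endo trajectory. C7 is the only new stereocenter and is fixed by inversion of the oxirane carbon set in the Sharpless step, while C8 keeps its C–O bond and C6 its Mitsunobu-set configuration, which together give the cis lactone with O6, C11 and O8 on one face. The step needs C- over O-alkylation and freedom from the stereoelectronic handicap of an endocyclic ester enolate, and both are secured by the exocyclic phosphoryl group, which keeps the carbanion nucleophilic while C11 turns out of the ester plane. Warming is kept moderate so that the C8 alkoxide does not attack phosphorus (the path to a cyclopropane), and the alkenyl iodide, silyl ether and PMB ether are inert to the base.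

Step 12
Reactants: 20 (4R,5R)-4-{(1R,3Z)-6-[(tert-butyldimethylsilyl)oxy]-1-hydroxy-3-methylhex-3-en-1-yl}-5-{(1Z)-2-iodo-3-[(4-methoxybenzyl)oxy]prop-1-en-1-yl}-3-methylideneoxolan-2-one
Product: 21 (1R,3Z)-6-[(tert-butyldimethylsilyl)oxy]-1-[(2R,3R)-2-{(1Z)-2-iodo-3-[(4-methoxybenzyl)oxy]prop-1-en-1-yl}-4-methylidene-5-oxooxolan-3-yl]-3-methylhex-3-en-1-yl 2-methylprop-2-enoate
Conditions: methacrylic anhydride, Et3N, DMAP (cat.), CH2Cl2, 0 °C to rt
Reagents that add atoms: methacrylic anhydride C=C(C)C(=O)OC(=O)C(C)=C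
Why: DMAP-catalysed acylation of the free secondary C8 hydroxyl by the anhydride is a standard esterification that should not disturb the lactone.

Step 13
Reactants: 21 (1R,3Z)-6-[(tert-butyldimethylsilyl)oxy]-1-[(2R,3R)-2-{(1Z)-2-iodo-3-[(4-methoxybenzyl)oxy]prop-1-en-1-yl}-4-methylidene-5-oxooxolan-3-yl]-3-methylhex-3-en-1-yl 2-methylprop-2-enoate
Product: 22 (1R,3Z)-6-hydroxy-1-[(2R,3R)-2-{(1Z)-2-iodo-3-[(4-methoxybenzyl)oxy]prop-1-en-1-yl}-4-methylidene-5-oxooxolan-3-yl]-3-methylhex-3-en-1-yl 2-methylprop-2-enoate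
Conditions: HF·pyridine, pyridine, THF, 0 °C to rt
Reagents that add atoms: none
Why: Buffered fluoride cleavage removes the primary silyl ether, while the PMB ether, the two acrylate units and the alkenyl iodide are inert to HF·pyridine.

Step 14
Reactants: 22 (1R,3Z)-6-hydroxy-1-[(2R,3R)-2-{(1Z)-2-iodo-3-[(4-methoxybenzyl)oxy]prop-1-en-1-yl}-4-methylidene-5-oxooxolan-3-yl]-3-methylhex-3-en-1-yl 2-methylprop-2-enoate
Product: 23 (1R,3Z)-1-[(2R,3R)-2-{(1Z)-2-iodo-3-[(4-methoxybenzyl)oxy]prop-1-en-1-yl}-4-methylidene-5-oxooxolan-3-yl]-3-methyl-6-oxohex-3-en-1-yl 2-methylprop-2-enoate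
Conditions: Dess–Martin periodinane, pyridine, CH2Cl2, 0 °C; used crude
Reagents that add atoms: none
Why: Dess–Martin oxidation under buffered non-basic conditions should give the β,γ-unsaturated aldehyde without moving the C1=C10 alkene into conjugation.

Step 15
Reactants: 23 (1R,3Z)-1-[(2R,3R)-2-{(1Z)-2-iodo-3-[(4-methoxybenzyl)oxy]prop-1-en-1-yl}-4-methylidene-5-oxooxolan-3-yl]-3-methyl-6-oxohex-3-en-1-yl 2-methylprop-2-enoate
Product: 24 (3S,6S,7R,8R)-3-hydroxy-15-[(4-methoxybenzyl)oxy]-8-(methacryloyloxy)germacra-1(10)Z,4Z,11(13)-trien-12,6-olide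
Conditions: CrCl2 (excess), NiCl2 (cat.), DMSO/THF, rt, slow addition at high dilution
Reagents that add atoms: none
Why: Nozaki–Hiyama–Kishi reaction, in which nickel catalysis converts the alkenyl iodide into an alkenylchromium species that adds to the aldehyde with retention of the Z alkene geometry, with the cis arms on the lactone and the Z C1=C10 alkene bringing the chain ends together for ten-membered ring closure; the (3S) configuration is hoped for from addition to the exposed aldehyde face but rests on substrate control only.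

Step 16
Reactants: 24 (3S,6S,7R,8R)-3-hydroxy-15-[(4-methoxybenzyl)oxy]-8-(methacryloyloxy)germacra-1(10)Z,4Z,11(13)-trien-12,6-olide
Product: 25 (1R,3S,6S,7R,8R,10S)-1,10-epoxy-3-hydroxy-15-[(4-methoxybenzyl)oxy]-8-(methacryloyloxy)germacra-4Z,11(13)-dien-12,6-olide
Conditions: mCPBA, solid NaHCO3 (buffer), CH2Cl2, 0 °C
Reagents that add atoms: 3-chloroperbenzoic acid O=C(OO)c1cccc(Cl)c1
Why: Hydroxyl-directed peracid epoxidation, in which C1=C10 is the only electron-rich alkene (C4=C5 carries three allylic oxygens and the other two are acrylates) and hydrogen bonding of the peracid to the homoallylic C3–OH should deliver oxygen to the face of the Z alkene that carries O3, giving the cis (1R,10S) oxirane.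

Step 17
Reactants: 25 (1R,3S,6S,7R,8R,10S)-1,10-epoxy-3-hydroxy-15-[(4-methoxybenzyl)oxy]-8-(methacryloyloxy)germacra-4Z,11(13)-dien-12,6-olide
Product: 26 (1R,3S,6S,7R,8R,10S)-3-acetoxy-1,10-epoxy-15-[(4-methoxybenzyl)oxy]-8-(methacryloyloxy)germacra-4Z,11(13)-dien-12,6-olide
Conditions: Ac2O, DMAP (cat.), pyridine, CH2Cl2, 0 °C
Reagents that add atoms: acetic anhydride CC(=O)OC(C)=O
Why: DMAP-catalysed acetylation of the allylic C3 hydroxyl is a standard esterification that also removes the hydroxyl that could attack the oxirane across the ring.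

Step 18
Reactants: 26 (1R,3S,6S,7R,8R,10S)-3-acetoxy-1,10-epoxy-15-[(4-methoxybenzyl)oxy]-8-(methacryloyloxy)germacra-4Z,11(13)-dien-12,6-olide
Product: 27 (1R,3S,6S,7R,8R,10S)-3-acetoxy-1,10-epoxy-15-hydroxy-8-(methacryloyloxy)germacra-4Z,11(13)-dien-12,6-olide
Conditions: DDQ, CH2Cl2/pH 7 buffer, 0 °C
Reagents that add atoms: none
Why: Oxidative cleavage of the PMB ether by DDQ through the benzylic oxocarbenium ion and its hydrolysis frees C15–OH without touching the esters, the oxirane or the electron-poor alkenes.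

Compound list
1 | 3-[(tert-butyldimethylsilyl)oxy]propanal | O=CCCO[Si](C)(C)C(C)(C)C | starting material
2 | ethyl 2-[bis(2,2,2-trifluoroethoxy)phosphoryl]propanoate | CCOC(=O)C(C)P(=O)(OCC(F)(F)F)OCC(F)(F)F | starting material
3 | ethyl (2Z)-5-[(tert-butyldimethylsilyl)oxy]-2-methylpent-2-enoate | CCOC(=O)/C(C)=C\CCO[Si](C)(C)C(C)(C)C | intermediate
4 | (2Z)-5-[(tert-butyldimethylsilyl)oxy]-2-methylpent-2-en-1-ol | OC/C(C)=C\CCO[Si](C)(C)C(C)(C)C | intermediate
5 | {[(3Z)-5-bromo-4-methylpent-3-en-1-yl]oxy}(tert-butyl)dimethylsilane | BrC/C(C)=C\CCO[Si](C)(C)C(C)(C)C | intermediate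
6 | ethynylmagnesium bromide | C#C[Mg]Br | starting material
7 | tert-butyldimethyl{[(3Z)-4-methylhept-3-en-6-yn-1-yl]oxy}silane | C#CC/C(C)=C\CCO[Si](C)(C)C(C)(C)C | intermediate
8 | but-2-yne-1,4-diol | OCC#CCO | starting material
9 | 4-[(4-methoxybenzyl)oxy]but-2-yn-1-ol | OCC#CCOCc1ccc(OC)cc1 | intermediate
10 | sodium 2,2-bis(2-methoxyethoxy)-3-{[(4-methoxybenzyl)oxy]methyl}-2,5-dihydro-1,2-oxaluminol-2-uide (cyclic alkenylaluminate, not isolated) | [Na+].COCCO[Al-]1(OCCOC)OCC=C1COCc1ccc(OC)cc1 | intermediate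
11 | (2Z)-3-iodo-4-[(4-methoxybenzyl)oxy]but-2-en-1-ol | OC/C=C(I)/COCc1ccc(OC)cc1 | intermediate
12 | (2Z)-3-iodo-4-[(4-methoxybenzyl)oxy]but-2-enal | O=C/C=C(I)/COCc1ccc(OC)cc1 | intermediate
13 | chloro{(1E,4Z)-7-[(tert-butyldimethylsilyl)oxy]-4-methylhepta-1,4-dien-1-yl}bis(cyclopentadienyl)zirconium (not isolated) | Cl[Zr](/C=C/C/C(C)=C\CCO[Si](C)(C)C(C)(C)C)(C1C=CC=C1)C1C=CC=C1 | intermediate
14 | {(1E,4Z)-7-[(tert-butyldimethylsilyl)oxy]-4-methylhepta-1,4-dien-1-yl}(methyl)zinc (not isolated) | C[Zn]/C=C/C/C(C)=C\CCO[Si](C)(C)C(C)(C)C | intermediate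
15 | rac-(2Z,5E,8Z)-11-[(tert-butyldimethylsilyl)oxy]-2-iodo-1-[(4-methoxybenzyl)oxy]-8-methylundeca-2,5,8-trien-4-ol | COc1ccc(COC/C(I)=C/C(O)/C=C/C/C(C)=C\CCO[Si](C)(C)C(C)(C)C)cc1 | intermediate
16 | (1R,2Z)-1-[(2R,3R)-3-{(2Z)-5-[(tert-butyldimethylsilyl)oxy]-2-methylpent-2-en-1-yl}oxiran-2-yl]-3-iodo-4-[(4-methoxybenzyl)oxy]but-2-en-1-ol (erythro; 6R,7R,8R) | COc1ccc(COC/C(I)=C/[C@@H](O)[C@H]2O[C@@H]2C/C(C)=C\CCO[Si](C)(C)C(C)(C)C)cc1 | intermediate
17 | (diethoxyphosphoryl)acetic acid | CCOP(=O)(CC(=O)O)OCC | starting material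
18 | (1S,2Z)-1-[(2S,3R)-3-{(2Z)-5-[(tert-butyldimethylsilyl)oxy]-2-methylpent-2-en-1-yl}oxiran-2-yl]-3-iodo-4-[(4-methoxybenzyl)oxy]but-2-en-1-yl (diethoxyphosphoryl)acetate (threo) | COc1ccc(COC/C(I)=C/[C@H](OC(=O)CP(=O)(OCC)OCC)[C@H]2O[C@@H]2C/C(C)=C\CCO[Si](C)(C)C(C)(C)C)cc1 | intermediate
19 | sodium salt of the C11 carbanion of the α-(diethoxyphosphoryl) lactone with free C8–OH (not isolated) | [Na+].COc1ccc(COC/C(I)=C/[C@@H]2OC([O-])=C(P(=O)(OCC)OCC)[C@@H]2[C@H](O)C/C(C)=C\CCO[Si](C)(C)C(C)(C)C)cc1 | intermediate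
20 | (4R,5R)-4-{(1R,3Z)-6-[(tert-butyldimethylsilyl)oxy]-1-hydroxy-3-methylhex-3-en-1-yl}-5-{(1Z)-2-iodo-3-[(4-methoxybenzyl)oxy]prop-1-en-1-yl}-3-methylideneoxolan-2-one | COc1ccc(COC/C(I)=C/[C@@H]2OC(=O)C(=C)[C@@H]2[C@H](O)C/C(C)=C\CCO[Si](C)(C)C(C)(C)C)cc1 | intermediate
21 | (1R,3Z)-6-[(tert-butyldimethylsilyl)oxy]-1-[(2R,3R)-2-{(1Z)-2-iodo-3-[(4-methoxybenzyl)oxy]prop-1-en-1-yl}-4-methylidene-5-oxooxolan-3-yl]-3-methylhex-3-en-1-yl 2-methylprop-2-enoate | COc1ccc(COC/C(I)=C/[C@@H]2OC(=O)C(=C)[C@@H]2[C@H](OC(=O)C(C)=C)C/C(C)=C\CCO[Si](C)(C)C(C)(C)C)cc1 | intermediate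
22 | (1R,3Z)-6-hydroxy-1-[(2R,3R)-2-{(1Z)-2-iodo-3-[(4-methoxybenzyl)oxy]prop-1-en-1-yl}-4-methylidene-5-oxooxolan-3-yl]-3-methylhex-3-en-1-yl 2-methylprop-2-enoate | COc1ccc(COC/C(I)=C/[C@@H]2OC(=O)C(=C)[C@@H]2[C@H](OC(=O)C(C)=C)C/C(C)=C\CCO)cc1 | intermediate
23 | (1R,3Z)-1-[(2R,3R)-2-{(1Z)-2-iodo-3-[(4-methoxybenzyl)oxy]prop-1-en-1-yl}-4-methylidene-5-oxooxolan-3-yl]-3-methyl-6-oxohex-3-en-1-yl 2-methylprop-2-enoate | COc1ccc(COC/C(I)=C/[C@@H]2OC(=O)C(=C)[C@@H]2[C@H](OC(=O)C(C)=C)C/C(C)=C\CC=O)cc1 | intermediate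
24 | (3S,6S,7R,8R)-3-hydroxy-15-[(4-methoxybenzyl)oxy]-8-(methacryloyloxy)germacra-1(10)Z,4Z,11(13)-trien-12,6-olide | C=C(C)C(=O)O[C@@H]1C/C(C)=C\C[C@H](O)/C(COCc3ccc(OC)cc3)=C\[C@@H]2OC(=O)C(=C)[C@@H]21 | intermediate
25 | (1R,3S,6S,7R,8R,10S)-1,10-epoxy-3-hydroxy-15-[(4-methoxybenzyl)oxy]-8-(methacryloyloxy)germacra-4Z,11(13)-dien-12,6-olide | C=C(C)C(=O)O[C@@H]1C[C@]2(C)O[C@@H]2C[C@H](O)/C(COCc3ccc(OC)cc3)=C\[C@@H]2OC(=O)C(=C)[C@@H]21 | intermediate
26 | (1R,3S,6S,7R,8R,10S)-3-acetoxy-1,10-epoxy-15-[(4-methoxybenzyl)oxy]-8-(methacryloyloxy)germacra-4Z,11(13)-dien-12,6-olide | C=C(C)C(=O)O[C@@H]1C[C@]2(C)O[C@@H]2C[C@H](OC(C)=O)/C(COCc3ccc(OC)cc3)=C\[C@@H]2OC(=O)C(=C)[C@@H]21 | intermediate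
27 | (1R,3S,6S,7R,8R,10S)-3-acetoxy-1,10-epoxy-15-hydroxy-8-(methacryloyloxy)germacra-4Z,11(13)-dien-12,6-olide (CNP0319155.2) | C=C(C)C(=O)O[C@@H]1C[C@]2(C)O[C@@H]2C[C@H](OC(C)=O)/C(CO)=C\[C@@H]2OC(=O)C(=C)[C@@H]21 | target

Total step count: 18.
Longest linear sequence: 15 steps (steps 1–4, then 8–18; the branch through steps 5–7 joins at step 8).

Steps most likely to fail

Step 11. The alkoxide released at C8 on ring opening may attack phosphorus, which transfers the phosphoryl group to oxygen and opens the way to cyclopropane closure. Alternatively the phosphonate carbanion may be too weak a nucleophile, so that C11–C7 bond formation stalls or 6-endo attack intrudes. The fallback sets out from 16 and comes back at 20. Mitsunobu esterification of 16 with allyl hydrogen malonate (PPh3, diisopropyl azodicarboxylate) should give the mixed allyl malonate F1 with inversion at C6. NaH in THF should then effect the same 5-exo-tet oxirane opening, now by a malonate carbanion that has no phosphorus to lose, giving the α-(allyloxycarbonyl) lactone F2. Pd(PPh3)4 with morpholine at 0 °C (Tsuji–Trost deallylation, expected to outpace insertion into the hindered alkenyl iodide) should give the lactone acid F3. Decarboxylative Mannich methylenation (aqueous CH2O, Et2NH, then NaOAc in AcOH, warm) should deliver 20.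

Step 15. Facial selectivity at the aldehyde during ring closure may be poor or reversed, and intermolecular coupling may compete if dilution is insufficient. The fallback sets out from 23 and comes back at 24. If closure delivers the (3R) alcohol F4 alone or mixed with 24, the crude carbinols are oxidised with Dess–Martin periodinane to the cross-conjugated macrocyclic enone F5. Corey–Bakshi–Shibata reduction with the (R)-2-methyl oxazaborolidine and catecholborane at −78 °C should then place hydride under reagent control (the alkenyl C4 side acting as the large group) and return 24.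

Step 16. Oxygen may be delivered to the wrong face of C1=C10 if the steric bias of the folded ring overrides hydrogen-bond direction by the homoallylic hydroxyl, and the free C3 hydroxyl may attack the new oxirane across the ring. The fallback sets out from 24 and comes back at 26. Acetylation first (Ac2O, DMAP, pyridine) gives the diene acetate F6. N-Bromosuccinimide in aqueous THF should form the bromonium ion on the face the peracid prefers, and water should open it at tertiary C10 from the other face, giving the bromohydrin F7. Ag2O in CH2Cl2 should then close the oxirane with inversion at C1, which puts the oxygen on the face opposite to that reached by direct epoxidation and gives 26.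

Further compounds
F1 | step 11 | (1S,2Z)-1-[(2S,3R)-3-{(2Z)-5-[(tert-butyldimethylsilyl)oxy]-2-methylpent-2-en-1-yl}oxiran-2-yl]-3-iodo-4-[(4-methoxybenzyl)oxy]but-2-en-1-yl prop-2-en-1-yl propanedioate | COc1ccc(COC/C(I)=C/[C@H](OC(=O)CC(=O)OCC=C)[C@H]2O[C@@H]2C/C(C)=C\CCO[Si](C)(C)C(C)(C)C)cc1
F2 | step 11 | prop-2-en-1-yl (4R,5R)-4-{(1R,3Z)-6-[(tert-butyldimethylsilyl)oxy]-1-hydroxy-3-methylhex-3-en-1-yl}-5-{(1Z)-2-iodo-3-[(4-methoxybenzyl)oxy]prop-1-en-1-yl}-2-oxooxolane-3-carboxylate (C3 epimers) | COc1ccc(COC/C(I)=C/[C@@H]2OC(=O)C(C(=O)OCC=C)[C@@H]2[C@H](O)C/C(C)=C\CCO[Si](C)(C)C(C)(C)C)cc1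
F3 | step 11 | (4R,5R)-4-{(1R,3Z)-6-[(tert-butyldimethylsilyl)oxy]-1-hydroxy-3-methylhex-3-en-1-yl}-5-{(1Z)-2-iodo-3-[(4-methoxybenzyl)oxy]prop-1-en-1-yl}-2-oxooxolane-3-carboxylic acid (C3 epimers) | COc1ccc(COC/C(I)=C/[C@@H]2OC(=O)C(C(=O)O)[C@@H]2[C@H](O)C/C(C)=C\CCO[Si](C)(C)C(C)(C)C)cc1
F4 | step 15 | (3R,6S,7R,8R)-3-hydroxy-15-[(4-methoxybenzyl)oxy]-8-(methacryloyloxy)germacra-1(10)Z,4Z,11(13)-trien-12,6-olide | C=C(C)C(=O)O[C@@H]1C/C(C)=C\C[C@@H](O)/C(COCc3ccc(OC)cc3)=C\[C@@H]2OC(=O)C(=C)[C@@H]21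
F5 | step 15 | (6S,7R,8R)-15-[(4-methoxybenzyl)oxy]-8-(methacryloyloxy)-3-oxogermacra-1(10)Z,4Z,11(13)-trien-12,6-olide | C=C(C)C(=O)O[C@@H]1C/C(C)=C\CC(=O)/C(COCc3ccc(OC)cc3)=C\[C@@H]2OC(=O)C(=C)[C@@H]21
F6 | step 16 | (3S,6S,7R,8R)-3-acetoxy-15-[(4-methoxybenzyl)oxy]-8-(methacryloyloxy)germacra-1(10)Z,4Z,11(13)-trien-12,6-olide | C=C(C)C(=O)O[C@@H]1C/C(C)=C\C[C@H](OC(C)=O)/C(COCc3ccc(OC)cc3)=C\[C@@H]2OC(=O)C(=C)[C@@H]21
F7 | step 16 | (1S,3S,6S,7R,8R,10S)-3-acetoxy-1-bromo-10-hydroxy-15-[(4-methoxybenzyl)oxy]-8-(methacryloyloxy)germacra-4Z,11(13)-dien-12,6-olide | C=C(C)C(=O)O[C@@H]1C[C@](C)(O)[C@@H](Br)C[C@H](OC(C)=O)/C(COCc3ccc(OC)cc3)=C\[C@@H]2OC(=O)C(=C)[C@@H]21
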